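## The problem

The target 32 is a bicyclo[2.2.2]oct-5-en-2-one. Its bridgeheads C2 (CH) and C5 (quaternary) are joined by the keto bridge C1–C10, the alkene bridge C3=C4 (methyl on C4) and the ethano bridge C1'–C2' (6-methylhepta-1,5-dien-2-yl on C1'). The C5–C10 bond is shared with cyclohexane ring B (C5 to C10), which carries a trans-fused α-methyl-γ-lactone (oxygen on C6, C11 on C7, carbonyl C12).

Seven stereocentres must be set, two of them (C5, C10) vicinal quaternary carbons. Only C10 can be bought; it has to direct C1' across ring A and, through a tether, C5 and C2.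

On the ring B chair the C10 methyl is axial on one face and C4 axial on the other, so C6 and C7 are screened from both sides. Both lactone bonds are equatorial and H7 sits in the pocket under C4 and its methyl, so C6, C7 and C11 are better left to equilibration than to reagent approach.

The 1,5-diene side chain rules out hydrogenation, hydroboration, peracids, ozone and hot protic acid. The lactone α-carbon C11 can epimerise, and any intermediate with carbonyls on both C1 and C3 is a 1,3-diketone that enolises at C2.

The key step rests on one feature: C5 is β to a ring B carbonyl on C7 (through C6) and is linked through C4 and C3 to C2. With C3 as the ketone of an acyl arm on C2, the enolate carbon C4 can be delivered to C5, closing the six-membered ring C2–C3–C4–C5–C2'–C1' of the bicycle.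

That closure leaves two ketones (C3, C7) and two α-positions of the C7 carbonyl (C6, C8) to be told apart, and the plan must provide for both.

## Retrosynthesis

**32 to 29 (lactone).** Target 32 is unmasked from dioxolane 31. The lactone of 31 is cut at O–C12 and the C6 carbinol is taken back to a ketone, giving keto acid 29. This is preferred to the conjugate reduction of butenolide 27: a reagent reaches C7 only from the face of the C10 methyl and would give the cis-fused lactone. In 29, C7 is α to a ketone and places its side chain equatorially by equilibration. The forward steps need a reduction that gives the equatorial C6 alcohol (electron transfer, not hydride) and a base equilibration of C11.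

**29 to 24 (carbonyl transposition).** The 1,4-keto acid 29 is the hydrolytic isomer of butenolide 27 (C12–O cut, proton moved from C6 to C11). Butenolide 27 is cut at C7=C11 to phosphonate ester 26, and 26 at the ester to α-ketol 24 and acid 25. The carbonyl that the key step leaves on C7 is used once to bind C11 and is then moved to C6, where the stereochemistry needs it. Direct alkylation of a C6 ketone would require a separate 1,2-transposition first.

**24 to 21 (C6 oxygen).** Ketol 24 comes from enone 23 by conjugate reduction, and 23 from enone 21 by enolate hydroxylation. The C8=C9 double bond is functional: in 21, C10 is quaternary and C8 is sp2, so the C7 carbonyl can enolise only toward C6. In the saturated ketone both kinetic and thermodynamic enolisation would go to C8.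

**21 to 15 (C3=C4).** The alkene is taken back to the C3 ketone of 15 through enol triflate 19. C2 is a bridgehead, so the enolate can form only toward C4. Ring B must have no acidic proton while the hindered C4–H is removed, hence silyl dienol ether 17. The mask costs one step and is removed in the work-up of the triflate reduction.

**15 to 14 (key step).** Cutting C4–C5 opens the bicycle to decalin 14: a propanoyl group on C2, the side chain on C1', a dioxolane on C1 and a cross-conjugated dienone in ring B. The neighbouring cuts (C1–C2 with C1'–C2', C5–C10, or C1–C2 with C1–C10) all need strained or fully substituted small-ring precursors; this one needs a Wieland–Miescher-type decalin. The forward reaction must form a quaternary carbon next to another; tethering and reversibility should allow this. The dioxolane is essential, because a free C1 ketone would turn C2 into a 1,3-diketone carbon whose anion cannot close.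

**14 to 4 (ring A substituents).** Ketone 14 is the oxidation product of carbinol 13, which is the ketal of aldol 12. Aldol 12 is cut at C2–C3 and at C1'–side chain to enone 4, propanal 8 and cuprate 10, joined in one three-component operation. Cuprate 10 comes from hydrazone 7 (ketone 5 and hydrazide 6) by a Shapiro reaction.

**4 to 1 (two dehydrogenations).** Enone 4 is taken back through dienone 2 to (R)-Wieland–Miescher ketone 1. The order matters: once ring B is a cross-conjugated dienone it has no α-hydrogen and is inert to ketalisation. The C1 ketone can then be enolised, and later ketalised, without a protecting group on ring B.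

## Roads not taken

**Alternative 1:** The cut removes C1–C2 and C1'–C2' together and leads to cyclobutanone A1 (C1, C2', C5, C10 in the four-membered ring, a Z-dienoate on C5). In the forward step [Rh(cod)Cl]2 with a phosphine would insert into the C1–C2' bond and the tethered (Z)-alkene C2=C1' would insert, giving A2.
- Merits: both six-membered rings of the bicycle and C2 form in one catalytic step. The C3=C4 alkene is already present. Ring B and the lactone, with C6, C7, C10 and C11, could come from a santonin-type chiral-pool compound. On stereochemical economy this road is better than the chosen one, which spends six steps on the lactone.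
- Weak points: A1 is a cyclobutanone fused trans across the two quaternary carbons C5 and C10 (C1 and C2' are trans on ring B in the target), a strained and hard-to-make substrate. The metal must choose C1–C2' over C1–C10; decarbonylation competes; the Z-alkene of an electron-poor dienoate can isomerise. A2 carries an ester on C1', so the side chain costs further steps, ending with a methylenation beside the C1 ketone and the lactone.
- Against it the chosen plan sets a textbook key step, a precursor 14 reached in five steps, and the side chain installed intact in one operation.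

**Alternative 2:** The cut is C5–C10. The silyl ketene acetal of six-membered lactone A3 would rearrange (Ireland–Claisen, boat transition state) to acid A4, forming C10–C5 as C3–O breaks.
- Merits: the two vicinal quaternary carbons are joined in a sigmatropic step with chirality transfer from C3. The alkene arrives at C3=C4 without any triflate chemistry, which would save steps 8 to 10 of the chosen route.
- Weak points: enolisation of A3 places a silyloxy group (on C1) β to the enolate, inviting elimination. The step must make a bond between two fully substituted carbons through a boat. A4 has no ring B: C6 is a protected hydroxymethyl and C9 a carboxylic acid on neopentyl carbons, so ring B and the lactone must still be annulated at the most hindered site.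
- The chosen plan sets against this road's better alkene placement that ring B and C10 are bought with the starting material.

**Alternative 3:** The cut removes C1–C2 and C1–C10, with C1 supplied by carbon monoxide. [Rh(CO)2Cl]2 under CO would open the C4–C10 bond of vinylcyclopropane A5 and close the ketone ring, giving A6.
- Merits: the lactone is in place before the key step. C1 needs no protecting group at all, which would remove steps 5 and 17 of the chosen route. From A5 onward this is the shortest road on paper.
- Weak points: all three cyclopropane carbons of A5 (C4, C5, C10) are fully substituted and shared with two rings, so the synthesis of A5 is the real problem. The metal must cleave C4–C10 and not C4–C5. A6 still needs its C3 enol acetate replaced by hydrogen and its side-chain ketone methylenated selectively over the C1 ketone.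
- The chosen plan sets a simple precursor and a well-known ring closure against the shorter endgame.

Key step: step 7

Remark on the chemistry: the locants C1 to C12, C1' and C2' of the target core are kept for all intermediates; (R)-Wieland–Miescher ketone and 2-(diethoxyphosphoryl)propanoic acid are taken as commercial; centres that are later planarised or equilibrated (C2 and the carbinol carbon of 12 and 13, C4 of 15 to 17, C6 of 23 to 27, C11 of 28 to 30) are carried as mixtures and left open in the SMILES.

## Steps

Step 1
Reactants: 1 (R)-Wieland–Miescher ketone
Product: 2 (8aR)-8a-methyl-3,4-dihydronaphthalene-1,6(2H,8aH)-dione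
Conditions: DDQ (1.3 equiv), 1,4-dioxane, reflux
Reagents that add atoms: none
Why: DDQ dehydrogenation of a cyclohexenone to the cross-conjugated cyclohexadienone (hydride abstraction from the α'-dienol); the saturated C1 ketone cannot form a conjugated dienol and is left alone, and the quaternary C10 is untouched.

Step 2
Reactants: 2 (8aR)-8a-methyl-3,4-dihydronaphthalene-1,6(2H,8aH)-dione
Product: 4 (8aR)-8a-methyl-4,8a-dihydronaphthalene-1,6-dione, via lithium enolate 3 (not isolated)
Conditions: LiN(iPr)2, THF, −78 °C; then PhS(Cl)=NtBu, −78 °C
Reagents that add atoms: none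
Why: Mukaiyama dehydrogenation; the dienone ring has no α-hydrogen, so the amide base removes only the C2 proton of the C1 ketone, and the enolate–sulfinimidoyl adduct eliminates at −78 °C to the C2=C1' enone without exposing the base-sensitive skipped dienone to heat.

Step 3
Reactants: 5 6-methylhept-5-en-2-one; 6 2,4,6-triisopropylbenzenesulfonohydrazide
Product: 7 (E)-2,4,6-triisopropyl-N'-(6-methylhept-5-en-2-ylidene)benzenesulfonohydrazide
Conditions: MeOH, HCl (cat.), rt
Reagents that add atoms: none
Why: acid-catalysed hydrazone condensation; the triisopropylphenyl group is chosen because it prevents ortho-lithiation in the Shapiro reaction of the next step.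

Step 4
Reactants: 7 (E)-2,4,6-triisopropyl-N'-(6-methylhept-5-en-2-ylidene)benzenesulfonohydrazide; 4 (8aR)-8a-methyl-4,8a-dihydronaphthalene-1,6-dione; 8 propanal
Product: 12 aldol adduct (3S,8aR)-2-(1-hydroxypropyl)-8a-methyl-3-(6-methylhepta-1,5-dien-2-yl)-3,4-dihydronaphthalene-1,6(2H,8aH)-dione, via alkenyllithium 9 (not isolated), via Gilman cuprate 10 (not isolated), via lithium enolate 11 (not isolated)
Conditions: n-BuLi (2.1 equiv), THF, −78 → 0 °C; CuBr·SMe2 (0.5 equiv per alkenyllithium), −78 °C; then 4, −78 °C; then 8, −78 °C; H2O
Reagents that add atoms: none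
Why: the Shapiro reaction (deprotonation of the methyl group, loss of sulfinate and N2) gives the 2-lithio-1-alkene 9; its Gilman cuprate 10 adds 1,4 to the only unhindered enone of 4 (the dienone β-carbons are fully substituted or neopentyl), axially and anti to the pseudo-axial C10 methyl, which sets C1'; enolate 11 is trapped by propanal in an aldol addition (three-component coupling), with C2 and the carbinol carbon left uncontrolled because both are equilibrated or planarised later.

Step 5
Reactants: 12 aldol adduct
Product: 13 C1 ethylene ketal of 12 (2-(1-hydroxypropyl) dienone with a 1,3-dioxolane on C1)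
Conditions: TMSOCH2CH2OTMS, TMSOTf (cat.), CH2Cl2, −78 → −20 °C; pyridine quench
Reagents that add atoms: 1,2-bis(trimethylsilyloxy)ethane, C[Si](C)(C)OCCO[Si](C)(C)C
Why: Noyori ketalisation (aprotic silyl transfer at low temperature) converts the saturated C1 ketone; the cross-conjugated dienone carbonyl is too weakly electrophilic to react and the acid-sensitive 1,5-diene is spared; no stereocentre is touched.

Step 6
Reactants: 13 C1 ethylene ketal of 12
Product: 14 propanoyl dienone (C1 dioxolane; propanoyl on C2 cis to the C1' side chain; both anti to the C10 methyl)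
Conditions: Dess–Martin periodinane, CH2Cl2, 0 °C → rt
Reagents that add atoms: none
Why: Dess–Martin oxidation of the secondary carbinol to the ethyl ketone under near-neutral conditions; with C1 masked, C2 carries a single carbonyl and the 1,3-diketone acidity is absent; 14 is drawn as the more stable C2 epimer (equatorial acyl) and its epimer, if present, converges in step 7.

Step 7
Reactants: 14 propanoyl dienone
Product: 15 tricyclic bicyclo[2.2.2]octan-3-one (C1 dioxolane; C4 methyl as epimers; ring B cyclohex-8-en-7-one)
Conditions: KOtBu (0.3 equiv), t-BuOH/THF, 0 °C → rt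
Reagents that add atoms: none
Why: Intramolecular Michael addition of a ketone enolate to a 4,4-disubstituted cyclohexa-2,5-dienone, a known route to bicyclo[2.2.2]octanones. Catalytic tert-butoxide equilibrates the enolates of the propanoyl group: the C2 enolate only epimerises C2, while the C4 enolate attacks C5 once the acyl arm lies on the face of ring A anti to the C10 methyl. The ring C2–C3–C4–C5–C2'–C1' closes in a 6-(enolendo)-exo-trig mode through a boat of ring A with C2 and C5 as bow and stern. C5 is set by the tether, because the arm hangs from C2, which lies on the side of the dienone plane opposite to the C10 methyl, so only that face of C5 is within reach; C2 is fixed as a bridgehead in the same event, and C4 stays an epimerisable mixture that is planarised in step 9. The step needs site selectivity between the two β-carbons of the dienone, and geometry secures it: C9 is held anti to C2 about the C1–C10 bond, so no six-membered transition state reaches it. The fully substituted C5 is attacked only because the donor is tethered and the addition is reversible, the product being favoured by the exchange of a C=C π bond for a C–C σ bond. Protonation of the ring B dienolate by tert-butanol leaves the C8=C9 enone, in which C6 is the only enolisable position of ring B.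

Step 8
Reactants: 15 tricyclic bicyclo[2.2.2]octan-3-one
Product: 17 ring B tert-butyldimethylsilyl dienol ether (C6=C7–OSi; C8=C9; C3 ketone), via lithium dienolate 16 (not isolated)
Conditions: LiN(iPr)2, THF, −78 °C; TBSCl, DMPU, −78 → 0 °C
Reagents that add atoms: tert-butyldimethylsilyl chloride, C[Si](C)(Cl)C(C)(C)C
Why: kinetic deprotonation with the bulky amide takes a C6 methylene proton (α' of the enone) in preference to the tertiary neopentyl C4–H of the C3 ketone; O-silylation gives the 2-silyloxy-1,3-diene, which leaves ring B without an acidic proton for step 9.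

Step 9
Reactants: 17 ring B tert-butyldimethylsilyl dienol ether
Product: 19 C3 enol triflate (C3(OTf)=C4–CH3), via potassium enolate 18 (not isolated)
Conditions: KN(SiMe3)2, THF, −78 → 0 °C; Comins' reagent, −78 °C → rt
Reagents that add atoms: Comins' reagent, O=S(=O)(N(c1ccc(Cl)cn1)S(=O)(=O)C(F)(F)F)C(F)(F)F
Why: enol triflate formation; C4–H is now the only acidic proton (the bridgehead C2 cannot enolise, Bredt's rule), so the enolate forms regiospecifically toward C4 and is O-triflated by the reactive pyridyl triflimide.

Step 10
Reactants: 19 C3 enol triflate
Product: 21 tricyclic enone with the C3=C4 alkene (C1 dioxolane; ring B cyclohex-8-en-7-one), via silyl dienol ether 20 (not isolated)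
Conditions: Pd(OAc)2 (cat.), PPh3, HCO2H, Bu3N, DMF, 60 °C; then Bu4NF, THF, 0 °C
Reagents that add atoms: none
Why: palladium-catalysed formate reduction of a vinyl triflate (oxidative addition to zerovalent palladium, formate exchange, loss of CO2, C–H reductive elimination) gives the trisubstituted alkene without touching isolated alkenes; fluoride then cleaves the silyl dienol ether and protonation at C6 returns the enone.

Step 11
Reactants: 21 tricyclic enone with the C3=C4 alkene
Product: 23 6-hydroxy enone (C6 epimers), via potassium dienolate 22 (not isolated)
Conditions: KN(SiMe3)2, THF, −78 °C; 2-(phenylsulfonyl)-3-phenyloxaziridine, −78 °C; H2O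
Reagents that add atoms: 2-(phenylsulfonyl)-3-phenyloxaziridine, O=S(=O)(c1ccccc1)N1OC1c1ccccc1
Why: Davis hydroxylation of an enolate; ring B of 21 can enolise only toward C6 (C10 is quaternary, C8 is sp2), so oxygen is delivered regiospecifically, and the oxaziridine does not epoxidise the isolated alkenes at −78 °C; the configuration at C6 does not matter because C6 is planarised in step 15.

Step 12
Reactants: 23 6-hydroxy enone
Product: 24 6-hydroxy-7-ketone (saturated ring B α-ketol)
Conditions: [(Ph3P)CuH]6, PhMe/THF, H2O, rt
Reagents that add atoms: none
Why: conjugate reduction with Stryker's reagent; copper hydride adds to the enone β-carbon C9 and water protonates the copper enolate, while isolated alkenes, the ketal and the free hydroxyl are inert to this reagent.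

Step 13
Reactants: 24 6-hydroxy-7-ketone; 25 2-(diethoxyphosphoryl)propanoic acid
Product: 26 C6 2-(diethoxyphosphoryl)propanoate of 24
Conditions: DCC, DMAP (cat.), CH2Cl2, 0 °C → rt
Reagents that add atoms: none
Why: Steglich esterification; DMAP catalysis is needed for the neopentyl secondary alcohol, and the neutral conditions leave the α-ketol intact.

Step 14
Reactants: 26 C6 2-(diethoxyphosphoryl)propanoate of 24
Product: 27 fused α-methylbutenolide (C7=C11; lactone oxygen on C6; C1 dioxolane)
Conditions: KOtBu (1.05 equiv), THF, −78 → 0 °C
Reagents that add atoms: none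
Why: intramolecular Horner–Wadsworth–Emmons olefination of the C7 ketone by the tethered phosphonate anion, the standard butenolide synthesis from α-acyloxy ketones; the five-membered transition state overcomes hindrance that would stop an intermolecular olefination.

Step 15
Reactants: 27 fused α-methylbutenolide
Product: 29 6-keto acid (C6 ketone; 2-propanoic acid side chain equatorial on C7), via keto ester 28 (not isolated)
Conditions: NaOMe, MeOH, rt → 40 °C; then LiOH, H2O/THF, rt; dilute HCl to pH 4
Reagents that add atoms: lithium hydroxide, [Li+].[OH-]
Why: base-induced isomerisation of a γ-hydrogen butenolide to a γ-keto ester (as angelica lactone gives levulinate): methoxide removes the C6 proton, the 2-oxidofuran is protonated at C11 and the resulting enol lactone is opened irreversibly at C12, so the carbonyl moves from C7 to C6 with the C7–C11 bond in place; C7, now α to the ketone, equilibrates to the equatorial side chain with H7 under C4 (the configuration of 32), and hydroxide then saponifies the methyl ester of 28.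

Step 16
Reactants: 29 6-keto acid
Product: 31 trans-fused lactone with the C1 dioxolane (the ethylene ketal of 32), via hydroxy acid 30 (not isolated)
Conditions: Li, NH3(l)/THF, t-BuOH, −78 °C; NH4Cl; PPTS (cat.), PhMe, 50 °C; then KOtBu (cat.), t-BuOH, rt
Reagents that add atoms: none
Why: dissolving-metal reduction of the hindered C6 ketone (both faces are screened by the C4 and C10 methyls, so hydride delivery is unreliable) gives the more stable equatorial alcohol, trans to the C7 side chain; the carboxylate and the isolated alkenes are not reduced; acid-catalysed lactonisation closes the trans-fused γ-lactone, and catalytic tert-butoxide equilibrates C11 to the epimer with the methyl anti to C8, as in 32.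

Step 17
Reactants: 31 trans-fused lactone with the C1 dioxolane
Product: 32 target (CNP0385704.1)
Conditions: p-TsOH·H2O (cat.), THF/H2O, 40 °C
Reagents that add atoms: water, O
Why: acid-catalysed hydrolysis of the dioxolane, helped by relief of strain at the crowded C1; it is mild enough for the 1,5-diene, and the bridgehead C2 prevents both conjugation of the β,γ-unsaturated ketone and epimerisation.

## Compound list

1 | (R)-Wieland–Miescher ketone, (8aR)-8a-methyl-3,4,8,8a-tetrahydronaphthalene-1,6(2H,7H)-dione | C[C@@]12CCC(=O)C=C1CCCC2=O | starting material
2 | (8aR)-8a-methyl-3,4-dihydronaphthalene-1,6(2H,8aH)-dione | C[C@@]12C=CC(=O)C=C1CCCC2=O | intermediate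
3 | lithium enolate of 2 (O–C1=C2), not isolated | C[C@@]12C=CC(=O)C=C1CCC=C2O[Li] | intermediate
4 | (8aR)-8a-methyl-4,8a-dihydronaphthalene-1,6-dione | C[C@@]12C=CC(=O)C=C1CC=CC2=O | intermediate
5 | 6-methylhept-5-en-2-one | CC(=O)CCC=C(C)C | starting material
6 | 2,4,6-triisopropylbenzenesulfonohydrazide | CC(C)c1cc(C(C)C)c(S(=O)(=O)NN)c(C(C)C)c1 | starting material
7 | (E)-2,4,6-triisopropyl-N'-(6-methylhept-5-en-2-ylidene)benzenesulfonohydrazide | C/C(CCC=C(C)C)=N\NS(=O)(=O)c1c(C(C)C)cc(C(C)C)cc1C(C)C | intermediate
8 | propanal | CCC=O | starting material
9 | (6-methylhepta-1,5-dien-2-yl)lithium, not isolated | [Li]C(=C)CCC=C(C)C | intermediate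
10 | lithium bis(6-methylhepta-1,5-dien-2-yl)cuprate, not isolated | [Li+].C=C(CCC=C(C)C)[Cu-]C(=C)CCC=C(C)C | intermediate
11 | lithium enolate (O–C1=C2) of the 1,4-adduct, side chain on C1' anti to the C10 methyl, not isolated | C=C(CCC=C(C)C)[C@H]1CC2=CC(=O)C=C[C@@]2(C)C(O[Li])=C1 | intermediate
12 | aldol adduct, (3S,8aR)-2-(1-hydroxypropyl)-8a-methyl-3-(6-methylhepta-1,5-dien-2-yl)-3,4-dihydronaphthalene-1,6(2H,8aH)-dione, epimers at C2 and at the carbinol carbon | C=C(CCC=C(C)C)[C@H]1CC2=CC(=O)C=C[C@@]2(C)C(=O)C1C(O)CC | intermediate
13 | C1 ethylene ketal (1,3-dioxolane) of 12 | C=C(CCC=C(C)C)[C@H]1CC2=CC(=O)C=C[C@@]2(C)C2(OCCO2)C1C(O)CC | intermediate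
14 | propanoyl dienone, C1 ethylene ketal of (2R,3S,8aR)-8a-methyl-3-(6-methylhepta-1,5-dien-2-yl)-2-propanoyl-3,4-dihydronaphthalene-1,6(2H,8aH)-dione (acyl cis to the side chain, both anti to the angular methyl) | C=C(CCC=C(C)C)[C@H]1CC2=CC(=O)C=C[C@@]2(C)C2(OCCO2)[C@H]1C(=O)CC | intermediate
15 | tricyclic bicyclo[2.2.2]octan-3-one: C1 dioxolane, C4 methyl (epimers), side chain on C1' syn to the C3–C4 bridge, C10 methyl syn to the C1'–C2' bridge, ring B cyclohex-8-en-7-one | C=C(CCC=C(C)C)[C@H]1C[C@@]23C(C)C(=O)[C@@H]1C1(OCCO1)[C@]2(C)C=CC(=O)C3 | intermediate
16 | lithium dienolate of 15 (O–C7=C6, C8=C9), not isolated | C=C(CCC=C(C)C)[C@H]1C[C@@]23C(C)C(=O)[C@@H]1C1(OCCO1)[C@]2(C)C=CC(O[Li])=C3 | intermediate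
17 | ring B tert-butyldimethylsilyl dienol ether of 15 (C6=C7–OSi, C8=C9; C3 ketone) | C=C(CCC=C(C)C)[C@H]1C[C@@]23C(C)C(=O)[C@@H]1C1(OCCO1)[C@]2(C)C=CC(O[Si](C)(C)C(C)(C)C)=C3 | intermediate
18 | potassium enolate of 17 (O–C3=C4), not isolated | C=C(CCC=C(C)C)[C@H]1C[C@@]23C(C)=C(O[K])[C@@H]1C1(OCCO1)[C@]2(C)C=CC(O[Si](C)(C)C(C)(C)C)=C3 | intermediate
19 | C3 enol triflate (C3(OTf)=C4–CH3) with the ring B silyl dienol ether | C=C(CCC=C(C)C)[C@H]1C[C@@]23C(C)=C(OS(=O)(=O)C(F)(F)F)[C@@H]1C1(OCCO1)[C@]2(C)C=CC(O[Si](C)(C)C(C)(C)C)=C3 | intermediate
20 | C3=C4 alkene with the ring B silyl dienol ether, not isolated | C=C(CCC=C(C)C)[C@H]1C[C@@]23C(C)=C[C@@H]1C1(OCCO1)[C@]2(C)C=CC(O[Si](C)(C)C(C)(C)C)=C3 | intermediate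
21 | tricyclic enone: bicyclo[2.2.2]oct-3-ene with C4 methyl, C1 dioxolane, ring B cyclohex-8-en-7-one | C=C(CCC=C(C)C)[C@H]1C[C@@]23C(C)=C[C@@H]1C1(OCCO1)[C@]2(C)C=CC(=O)C3 | intermediate
22 | potassium dienolate of 21 (O–C7=C6, C8=C9), not isolated | C=C(CCC=C(C)C)[C@H]1C[C@@]23C(C)=C[C@@H]1C1(OCCO1)[C@]2(C)C=CC(O[K])=C3 | intermediate
23 | 6-hydroxy enone (C6 epimers; C7 ketone, C8=C9) | C=C(CCC=C(C)C)[C@H]1C[C@@]23C(C)=C[C@@H]1C1(OCCO1)[C@]2(C)C=CC(=O)C3O | intermediate
24 | 6-hydroxy-7-ketone (saturated ring B α-ketol, C6 epimers) | C=C(CCC=C(C)C)[C@H]1C[C@@]23C(C)=C[C@@H]1C1(OCCO1)[C@]2(C)CCC(=O)C3O | intermediate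
25 | 2-(diethoxyphosphoryl)propanoic acid | CC(C(=O)O)P(=O)(OCC)OCC | starting material
26 | C6 2-(diethoxyphosphoryl)propanoate of 24 | C=C(CCC=C(C)C)[C@H]1C[C@@]23C(C)=C[C@@H]1C1(OCCO1)[C@]2(C)CCC(=O)C3OC(=O)C(C)P(=O)(OCC)OCC | intermediate
27 | fused α-methylbutenolide (C7=C11, C12 lactone carbonyl, oxygen on C6; C6 epimers) | C=C(CCC=C(C)C)[C@H]1C[C@@]23C(C)=C[C@@H]1C1(OCCO1)[C@]2(C)CCC1=C(C)C(=O)OC13 | intermediate
28 | 6-keto methyl ester (methyl 2-propanoate side chain equatorial on C7, C11 epimers), not isolated | C=C(CCC=C(C)C)[C@H]1C[C@@]23C(C)=C[C@@H]1C1(OCCO1)[C@]2(C)CC[C@@H](C(C)C(=O)OC)C3=O | intermediate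
29 | 6-keto acid (2-propanoic acid side chain equatorial on C7, C11 epimers) | C=C(CCC=C(C)C)[C@H]1C[C@@]23C(C)=C[C@@H]1C1(OCCO1)[C@]2(C)CC[C@@H](C(C)C(=O)O)C3=O | intermediate
30 | 6-hydroxy acid (equatorial C6 hydroxyl trans to the C7 side chain), not isolated | C=C(CCC=C(C)C)[C@H]1C[C@@]23C(C)=C[C@@H]1C1(OCCO1)[C@]2(C)CC[C@@H](C(C)C(=O)O)[C@@H]3O | intermediate
31 | trans-fused lactone with the C1 dioxolane (ethylene ketal of 32) | C=C(CCC=C(C)C)[C@H]1C[C@@]23C(C)=C[C@@H]1C1(OCCO1)[C@]2(C)CC[C@H]1[C@H](C)C(=O)O[C@@H]13 | intermediate
32 | CNP0385704.1 | C=C(CCC=C(C)C)[C@H]1C[C@@]23C(C)=C[C@@H]1C(=O)[C@]2(C)CC[C@H]1[C@H](C)C(=O)O[C@@H]13 | target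

## Step count and least certain steps

Total: 17 steps. Longest linear sequence: 16 steps (1 to 32 through steps 1, 2 and 4 to 17); step 3 is a one-step branch.

**Step 7 (key step).** The closure onto the fully substituted C5, next to the quaternary C10, may be slow, or the equilibrium may favour the open dienone (retro-Michael). Prolonged base would then let the dienone isomerise through its C2' dienolate. The fallback makes the closure irreversible by silyl transfer instead of proton transfer. From 14 (equilibrated at C2 if needed), LiN(iPr)2 and TMSCl give the trimethylsilyl enol ether F1 of the propanoyl group; the dienone has no α-hydrogen, so only this enol ether forms. Catalytic Bu4N[Ph3SiF2] then triggers a fluoride-catalysed Mukaiyama–Michael closure with silyl transfer to the ring B trimethylsilyl dienol ether F2. K2CO3 in MeOH returns the route to 15.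

**Step 5.** Ketalisation of the C1 carbonyl is slow: it is flanked by a quaternary and a tertiary carbon and has the axial C1' side chain in a 1,3-relationship. The Lewis acid then has time to cause retro-aldol cleavage or dehydration of the β-hydroxy ketone, or cation capture by the neighbouring 1,1-disubstituted alkene. The fallback changes the protecting-group logic. From 12, the carbinol is capped as the triethylsilyl ether F3 (TESCl, imidazole), which tolerates longer and warmer exchange ketalisation (same reagent, −20 °C → rt) to the silyl ether ketal F4. Bu4NF returns the route to 13.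

**Step 4.** The basic organometallics may abstract a proton from the doubly allylic C2' methylene of 4, isomerising the skipped dienone before addition. The aldol trapping may also fail in the presence of the copper by-products (proton transfer, retro-aldol). The fallback separates the two bond formations and uses a non-basic nucleophile. Alkenyllithium 9 is quenched with 2-isopropoxy-4,4,5,5-tetramethyl-1,3,2-dioxaborolane to the alkenyl pinacol boronate F5. F5 is added to 4 with [Rh(cod)Cl]2 and aqueous K3PO4 in dioxane (Hayashi–Miyaura 1,4-addition) to give the 1,4-adduct ketone F6. LiN(iPr)2 and propanal then return the route to 12.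

**Step 11.** Oxygen transfer to the neopentyl C6, which lies between the C4 and C10 methyls, may be too slow. The enolate would then add to the sulfonimine by-product or be recovered on quench. The fallback is an oxidative α'-acetoxylation instead of enolate chemistry. From 21, Mn(OAc)3 in benzene at reflux gives the 6-acetoxy enone F7. K2CO3 in MeOH returns the route to 23.

**Step 16.** Facial selectivity at C6 may be poor, giving the axial alcohol and hence the cis-fused lactone; the equilibration of C11 may also be incomplete. The fallback uses kinetically controlled hydride delivery in place of electron transfer. Step 15 is interrupted after the methoxide stage and keto ester 28 is isolated. Reduction with NaBH4 and CeCl3·7H2O in MeOH should occur from the face of the C10 methyl, the other face being closed by the C4 methyl. The equatorial alkoxide lactonises onto the ester and, after the same C11 equilibration, the route is rejoined at 31.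

## Further compounds

F1 | step 7 | trimethylsilyl enol ether (C3=C4) of propanoyl dienone 14 | C=C(CCC=C(C)C)[C@H]1CC2=CC(=O)C=C[C@@]2(C)C2(OCCO2)[C@H]1C(O[Si](C)(C)C)=CC
F2 | step 7 | ring B trimethylsilyl dienol ether of 15 | C=C(CCC=C(C)C)[C@H]1C[C@@]23C(C)C(=O)[C@@H]1C1(OCCO1)[C@]2(C)C=CC(O[Si](C)(C)C)=C3
F3 | step 5 | triethylsilyl ether of aldol adduct 12 | C=C(CCC=C(C)C)[C@H]1CC2=CC(=O)C=C[C@@]2(C)C(=O)C1C(CC)O[Si](CC)(CC)CC
F4 | step 5 | triethylsilyl ether of ketal 13 | C=C(CCC=C(C)C)[C@H]1CC2=CC(=O)C=C[C@@]2(C)C2(OCCO2)C1C(CC)O[Si](CC)(CC)CC
F5 | step 4 | 4,4,5,5-tetramethyl-2-(6-methylhepta-1,5-dien-2-yl)-1,3,2-dioxaborolane | CC(C)=CCCC(=C)B1OC(C)(C)C(C)(C)O1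
F6 | step 4 | (3S,8aR)-8a-methyl-3-(6-methylhepta-1,5-dien-2-yl)-3,4-dihydronaphthalene-1,6(2H,8aH)-dione | C=C(CCC=C(C)C)[C@H]1CC2=CC(=O)C=C[C@@]2(C)C(=O)C1
F7 | step 11 | 6-acetoxy enone (C6 acetate of 23) | C=C(CCC=C(C)C)[C@H]1C[C@@]23C(C)=C[C@@H]1C1(OCCO1)[C@]2(C)C=CC(=O)C3OC(C)=O
F0 | step 16 | none | none
A1 | alternative 1 | trans-fused cyclobutanone with a (Z)-dienoate on C5 and the lactone in place | COC(=O)/C=C\C=C(\C)[C@]12CC(=O)[C@]1(C)CC[C@H]1[C@H](C)C(=O)O[C@@H]12
A2 | alternative 1 | tetracyclic keto lactone with a methyl ester on C1' | COC(=O)[C@H]1C[C@@]23C(C)=C[C@@H]1C(=O)[C@]2(C)CC[C@H]1[C@H](C)C(=O)O[C@@H]13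
A3 | alternative 2 | bicyclic six-membered lactone (oxygen on C3, carbonyl C9, α-carbon C10) on a cyclohexene with C4=C5 | C=C(CCC=C(C)C)[C@H]1CC(COCc2ccc(OC)cc2)=C(C)[C@@H]2OC(=O)C(C)[C@H](O[Si](C)(C)C(C)(C)C)[C@H]12
A4 | alternative 2 | bicyclo[2.2.2]octene with a C10 carboxylic acid | C=C(CCC=C(C)C)[C@H]1C[C@@]2(COCc3ccc(OC)cc3)C(C)=C[C@@H]1[C@@H](O[Si](C)(C)C(C)(C)C)[C@]2(C)C(=O)O
A5 | alternative 3 | vinylcyclopropane (cyclopropane C4, C5, C10; enol acetate C3=C2) with the lactone in place | CC(C)=CCCC(=O)[C@H]1C[C@@]23[C@@](C)(C(OC(C)=O)=C1)[C@]2(C)CC[C@H]1[C@H](C)C(=O)O[C@@H]13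
A6 | alternative 3 | tetracyclic C1 ketone with a C3 enol acetate and a side-chain ketone | CC(C)=CCCC(=O)[C@H]1C[C@@]23C(C)=C(OC(C)=O)[C@@H]1C(=O)[C@]2(C)CC[C@H]1[C@H](C)C(=O)O[C@@H]13
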